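The earlier runs and the new flask were generated by integration from invented constants; the scatter is artificial.

Start at the early readings: at 12.0 min the east run shows 95.8% electrophile and 4.7% target, together 100% of the charge. So count each lost electrophile as target, and treat the two columns as two separate measures of one loss.

in all of them: electrophile 0.50 M; gas 75 mM (held)

| charge | nucleophile | remark | time |
|---|---|---|---|
| east | 0.92 M | run made earlier |  |
| north-east | 1.1 M | run made earlier |  |
| south-east | 1 M | run made earlier |  |
| Wednesday's | 0.900 M |  | 80 min |
| Friday's | 1.40 M |  | 80 min |

| run | time / min | electrophile / % | target / % |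
|---|---|---|---|
| east | 6.00 | 98.7 | 1.8 |
| east | 12.0 | 95.8 | 4.7 |
| east | 25.0 | 91.7 | 7.8 |
| east | 40.0 | 86.9 | 13.3 |
| east | 80.0 | 78.5 | 23.1 |
| north-east | 8.00 | 95.9 | 3.2 |
| north-east | 20.0 | 91.8 | 7.9 |
| north-east | 40.0 | 84.6 | 15.7 |
| north-east | 60.0 | 79.3 | 21.4 |
| north-east | 80.0 | 73.8 | 26.7 |
| south-east | 6.00 | 97.0 | 1.9 |
| south-east | 12.0 | 96.5 | 4.5 |
| south-east | 25.0 | 90.5 | 9.3 |
| south-east | 40.0 | 86.3 | 12.3 |
| south-east | 80.0 | 75.8 | 24.2 |

(each reading ± 0.5 percentage points)

- at the start none of the gas is in solution

1. part of the electrophile that has reacted at the end, Wednesday's
2. part of the electrophile that has reacted at the end, Friday's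
3. what raising the concentration of nucleophile from its lowest to its highest value here does to the part of the electrophile that has reacted (changes below 5 percentage points count as none) (it falls / it rises / no change)

Suppose the electrophile fades in proportion to itself and to the nucleophile. Divide its fading rate in one flask by that in another, both read at 80 min: time drops out, and if the nucleophile has fallen by the same share in both flasks, the ratio of the logarithmic losses equals the ratio of the nucleophile charges. So take the natural logarithm of charged over remaining electrophile at 80 min and divide it by the nucleophile charge. From the electrophile column the runs average 0.272 M⁻¹. From the target column, taking the remainder as the charge less target, they average 0.282 M⁻¹.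

In the south-east run the two ways meet, at 0.277 M⁻¹ and 0.277 M⁻¹. In the east run they part, 0.263 M⁻¹ against 0.286 M⁻¹, but there the last two readings add to 102%, more than the charge. So at least one of them runs high, and with 0.5 percentage points on each reading it reads as scatter, not chemistry.

Take the mean of the two ways, 0.277 M⁻¹, as the loss per molar nucleophile, a pseudo-first-order figure with that equal fall of the nucleophile folded in. Raise e to minus this number times the charge to get the share left. My reckoning then gives 22.1% reacted in Wednesday's and 32.1% in Friday's, a rise of 10 points, beyond the margin. Friday's charge lies above the highest run, 1.1 M, and the readings carry no nucleophile column to test the folding.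

The forecast, taking the reaction as “first order in each of electrophile and nucleophile”, gives 22% and 32%, and says it rises.

The flasks give 21.9% for Wednesday's and 32.0% for Friday's: it rises, by 10 points.

    gas ⇌ free base, rate k1*(csat - [free base]) (kL = 1.09 h⁻¹)
    electrophile + nucleophile → acid set free + target (k = 0.234 M⁻¹ h⁻¹)
    acid set free + free base ⇌ salt of the base, settled at all times (K = 10700 M⁻¹)
    nucleophile + acid set free ⇌ protonated nucleophile, settled at all times (K = 2100 M⁻¹)

Read back from these results, the loss per molar nucleophile is 0.275 M⁻¹ in Wednesday's and 0.275 M⁻¹ in Friday's, beside 0.277 M⁻¹ from the runs; at 80.0 min Wednesday's keeps 79% of its nucleophile unbound and Friday's 79%. Now cut Friday's flask to 0.35 M of nucleophile, 0.700 equiv to the electrophile. The same number foretells 9.24% reacted. That flask gives 9.23%, with 90.8% of its electrophile left and 80% of its nucleophile unbound.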